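The flask holds 0.086 M of starting material against 0.0817 M of second substrate, with 8.6 µM of free enzyme at 37 °C; it is the epsilon run, followed up to the moment of choice. If each target takes one of each substrate, second substrate is the limiting reagent and the charges allow 95.0% of target. I carry this ceiling, second substrate charged over starting material charged.

| flask | starting material | second substrate | free enzyme | temperature | remark | time |
|---|---|---|---|---|---|---|
| epsilon | 0.086 M | 0.0817 M | 8.6 µM | 37 °C | the very flask that is asked about, followed so far |  |
| gamma | 0.086 M | 0.0817 M | 4.3 µM | 22 °C | run made earlier |  |
| flask | 0.086 M | 0.0817 M | 8.6 µM | 37 °C |  | 10 min |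

epsilon run (percent of the starting material charged)

| time / min | target / % |
|---|---|
| 2.00 | 54.8 |
| 4.00 | 68.6 |
| 6.00 | 76.6 |
| 8.00 | 79.4 |
| 10.0 | 81.6 |

gamma run (percent of the starting material charged)

| time / s | target / % |
|---|---|
| 20.0 | 2.4 |
| 25.0 | 3.2 |
| 40.0 | 4.9 |
| 60.0 | 8.6 |
| 120 | 16.1 |

(scatter of a reading: 0.5 percentage points)

- green: at 10 min add second substrate, 100% of the amount charged, then wait 5.0 min
- blue: at 10 min add free enzyme, 50.0% of the amount charged, then wait 5.0 min
- amber: change nothing and wait 5.0 min more
- violet: at 10 min raise the temperature by 15 K, then wait 5.0 min

- additions leave the volume as it is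
- the numbers in the tables scatter with a standard deviation of 0.5 percentage points
- a reading or a percentage of target counts all its forms, free or not

1. target, in percent of the starting material first charged, at 10 min
2. the option that brings most further target ("none" if no option brings more than 2 percentage points) (green / blue / amber / violet / none)
3. target present, in percent of the starting material first charged, after amber
4. target present, in percent of the starting material first charged, after violet

My ladder is built on the closing time: the gap below the ceiling divided by the rate at that moment. On the first rung, the epsilon reading stands at 54.8% after 2.00 min. Around 4.00 min the gap is 26 percentage points and the readings give 0.0545 min⁻¹ of the charge, so the closing time is 4.84 min. Around 8.00 min the gap is 16 points and the rate 0.0125 min⁻¹. Between these two moments the factor on the rate, 4.36, is larger than the factor on the gap, 1.69, so the closing time has stretched to 12.5 min. Gamma, with half the enzyme at 22 °C, ends 79 points below the ceiling, so it speaks of speed, not of where target stops.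

I take 81.6% for now. The wait of 5.0 min is shorter than the latest closing time, so amber should stay under 87.8%. I expect blue and violet to quicken the flask, but they keep a room of 13 points. Green lifts the ceiling to 100% and multiplies the second substrate present by 8.09. What remains of the starting material then falls pseudo-first-order, with a time of 2.37 min, which points to about 97.8%, so I choose green.

The forecast gives 81.5%, 85% after amber, 87% after violet and green as best, in its words “Green removes the ceiling and raises the rate about fivefold”, against my factor of 8.09.

The flask gives 82.0%, then 85.8% after amber and 89.2% after violet; green is best, bringing 14 points against 5 points for blue, 3.8 points for amber and 7.1 points for violet.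

    free enzyme → unfolded enzyme (k = 1.20 × 10⁻⁴ s⁻¹, Ea = 196 kJ mol⁻¹)
    starting material + free enzyme ⇌ starting complex (K = 150 L mol⁻¹, k = 48000 L mol⁻¹ s⁻¹, Ea = 15.0 kJ mol⁻¹, ΔH = 10.0 kJ mol⁻¹)
    second substrate + starting complex ⇌ ternary complex (K = 3.90 L mol⁻¹, k = 2.70 × 10⁵ L mol⁻¹ s⁻¹, Ea = 15.0 kJ mol⁻¹, ΔH = −10.0 kJ mol⁻¹)
    ternary complex → free enzyme + target (k = 340 s⁻¹, Ea = 55.0 kJ mol⁻¹)
    starting material + target ⇌ idle adduct, settled at all times (K = 260 L mol⁻¹, ΔH = −38.0 kJ mol⁻¹)
    (constants at 37 °C)

Left unchanged until 100 min, the flask reaches 93.9%, just under its ceiling of 95.0%. A neighbouring flask holds 0.34 M of starting material with the same second substrate, which is 0.240 equiv of second substrate to starting material. There the same division, second substrate charged over starting material charged, gives a ceiling of 24.0%. At 10.0 min this neighbour stands at 24.0% of target, with 53% of its starting material unbound and 0.19% of its second substrate left.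

Readings and results were computed on assumed constants.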